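**Two runs.** Wednesday's flask at 45 °C draws the curve I need. Its ratio [isomer of the product]/[target] reads 0.562 at 0.333 min and crosses one near 1.00 min. Target then bends flat, and the ratio reads 1.74 at 2.50 min. Sunday's flask at 18 °C reads 0.961 at 10.0 min.

the same everywhere: free catalyst 1.5 mM
- Sunday's: substrate 0.042 M; partner 0.112 M; temperature 18 °C; run made earlier
- Wednesday's: substrate 0.093 M; partner 0.112 M; temperature 45 °C; run made earlier
- Monday's: substrate 0.062 M; partner 0.056 M; temperature 18 °C; run made earlier
- south-east: substrate 0.062 M; partner 0.112 M; temperature 30 °C; time 6.0 min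
- south: substrate 0.062 M; partner 0.112 M; temperature 5 °C; time 6.0 min
- south-west: substrate 0.062 M; partner 0.112 M; temperature 55 °C; time 6.0 min
- west: substrate 0.062 M; partner 0.112 M; at 5 °C until 4.0 min, from then on at 55 °C; time 6.0 min

| run | time / min | target / % | isomer of the product / % |
|---|---|---|---|
| Sunday's | 1.33 | 26 | 0 |
| Sunday's | 2.50 | 37 | 10 |
| Sunday's | 4.00 | 48 | 21 |
| Sunday's | 5.00 | 54 | 28 |
| Sunday's | 8.00 | 53 | 43 |
| Sunday's | 10.0 | 51 | 49 |
| Wednesday's | 0.333 | 16 | 9 |
| Wednesday's | 0.667 | 25 | 21 |
| Wednesday's | 1.00 | 30 | 32 |
| Wednesday's | 1.33 | 32 | 42 |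
| Wednesday's | 2.00 | 34 | 55 |
| Wednesday's | 2.50 | 35 | 61 |
| Monday's | 0.833 | 6 | 0 |
| Monday's | 1.33 | 13 | 0 |
| Monday's | 2.50 | 20 | 4 |
| Monday's | 5.00 | 31 | 15 |
| Monday's | 10.0 | 38 | 31 |

(standard deviation of a reading: 1.5 percentage points)

- the numbers in the tables scatter with a standard deviation of 1.5 percentage points

1. which flask leads in share of target in all that became target or isomer of the product ("all alike" within 1.5 percentage points) (south-east / south / south-west / west / all alike)
2. share of target in all that became target or isomer of the product, south-east
3. share of target in all that became target or isomer of the product, south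
4. share of target in all that became target or isomer of the product, south-west
5. share of target in all that became target or isomer of the product, west

**Rest ratio.** I treat target and isomer of the product as a two-state pair, so the ratio should run into a level set by temperature, as under thermodynamic control. I draw ln(ratio) as a straight line in temperature through the two last readings. At 55 °C this gives 2.17, my rest ratio: the level of [isomer of the product]/[target] once the pair has relaxed. The share of target is then 1/(1+ratio), or 31.5 %. Both readings may still be drifting, and they carry their scatter.

**Reaching it.** Early in Wednesday's flask, isomer of the product gains 1.75 min⁻¹ per unit of target. That is a half-time of 0.396 min, shorter than west's hot stretch of 2.00 min. Wednesday's flask also turned 0.0577 M of substrate into the pair by 1.00 min, and west is charged with 0.062 M. So I expect south-west and west both at the rest share, whatever west did while cold. South, at 5 °C, is colder than Sunday's flask, whose share read 78.7 % at 2.50 min, so I put south first.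

**The forecast.** It names south as leader, with 43 % for south-east, 92 % for south, 47 % for south-west and 50 % for west. Its ground is that “selectivity seems to depend on target accumulated, not on time”. My two hot values differ from its values: I hold 31.5 % for both.

**The flasks.** South leads with 87.7 %; south-east gives 41.3 %, south-west 31.9 % and west 31.9 %.

    substrate + free catalyst → catalyst intermediate A (k = 220 L mol⁻¹ min⁻¹, Ea = 47.0 kJ mol⁻¹)
    partner + catalyst intermediate A ⇌ catalyst intermediate B (K = 4.20 L mol⁻¹, k = 140 L mol⁻¹ min⁻¹, Ea = 48.0 kJ mol⁻¹, ΔH = −25.0 kJ mol⁻¹)
    catalyst intermediate B → catalyst intermediate C (k = 30.0 min⁻¹, Ea = 69.0 kJ mol⁻¹)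
    catalyst intermediate C → free catalyst + target (k = 3.90 min⁻¹, Ea = 80.0 kJ mol⁻¹)
    target ⇌ isomer of the product (K = 0.970, k = 0.0500 min⁻¹, Ea = 75.0 kJ mol⁻¹, ΔH = 12.0 kJ mol⁻¹)
    2 catalyst intermediate B ⇌ resting dimer, settled at all times (K = 550 L mol⁻¹, ΔH = −15.0 kJ mol⁻¹)
    (constants at 5 °C)

**Hot end.** In south-west the relaxation half-life of the pair by its own step is 0.0675 min, far shorter than 6.0 min. The end ratio of south-west is 2.14. The temperature dependence of the conversion of target into isomer of the product carries 47 points of the 56 points gap between south-west and south; without it the gap is 9.2 points. A neighbour of south-west with 0.028 M of partner ends with 0 % of its partner and 52.4 % of its substrate left, yet its ratio is 2.14, beside my rest ratio of 2.17, and its share is 31.9 %.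

(The runs are calculated for an exercise; scatter was added.)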